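Everything rests on making ring D de novo. Ring D carries a para oxygen pair on C1 (the ether oxygen to ring C) and C4, further oxygens on C2 and C6, ring E on C5 and hydrogen on C3, which is the imprint of a Dötz benzannulation. In one operation an alkenyl(methoxy)carbene chromium complex, ethoxyacetylene and one CO ligand form C3–C4, C1–C2 and C1–C6 and deliver the ring D–E biaryl with the C1 oxygen as its only free hydroxyl among seven oxygens. The precursor is the (E)-β-methoxyvinyl carbene complex bearing the trimethoxyphenyl ring E on its α-carbon. Two such phenols are then joined to a ring A–B–C dibromide and all nineteen alkyl ethers are cleaved.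

Key step: step 5

Assumption: compounds 1, 6, 11, 17, 18 and 23 are taken as purchasable (11 as its hexane solution); either alkene isomer of the carbene precursor would converge, because its β-carbon becomes aromatic C6 of ring D.

Step 1
Reactants: 1 2-(2,4,6-trimethoxyphenyl)acetic acid
Product: 2 methyl 2-(2,4,6-trimethoxyphenyl)acetate
Conditions: MeOH, H2SO4 (cat.), reflux
Reagents that add atoms: methanol, CO
Why: Fischer esterification of an unhindered arylacetic acid, driven by methanol as solvent, with the aryl methyl ethers inert to catalytic acid.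

Step 2
Reactants: 2 methyl 2-(2,4,6-trimethoxyphenyl)acetate
Product: 4 methyl (E)-3-methoxy-2-(2,4,6-trimethoxyphenyl)prop-2-enoate, via sodium formyl ester enolate 3 (not isolated)
Conditions: NaH, HCO2Me, THF, 0 °C → rt; then Me2SO4, DMF, rt
Reagents that add atoms: methyl formate, COC=O; dimethyl sulfate, COS(=O)(=O)OC
Why: Crossed Claisen condensation (formylation) of the ester enolate followed by O-methylation of the hard enolate oxygen, the standard construction of β-methoxyacrylates, which should favour the E isomer with methoxy trans to the ester.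

Step 3
Reactants: 4 methyl (E)-3-methoxy-2-(2,4,6-trimethoxyphenyl)prop-2-enoate
Product: 5 (E)-3-methoxy-2-(2,4,6-trimethoxyphenyl)prop-2-enoic acid
Conditions: KOH, MeOH/H2O, 60 °C; then cold dil. HCl to pH 3
Reagents that add atoms: potassium hydroxide, [K+].[OH-]
Why: Saponification of the methyl ester by acyl–oxygen cleavage; the enol ether is a vinylogous carbonate and should survive hydroxide and brief cold acid.

Step 4
Reactants: 5 (E)-3-methoxy-2-(2,4,6-trimethoxyphenyl)prop-2-enoic acid; 6 chromium hexacarbonyl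
Product: 10 pentacarbonyl[(E)-1,3-dimethoxy-2-(2,4,6-trimethoxyphenyl)prop-2-en-1-ylidene]chromium, via acid chloride 7 (not isolated), via disodium pentacarbonylchromate 8 (not isolated), via sodium acylchromate 9 (not isolated)
Conditions: Me2C=C(Cl)NMe2, CH2Cl2, 0 °C → rt, evaporate; Na2Cr(CO)5 [Cr(CO)6, sodium naphthalenide, THF, −78 °C], −78 → 0 °C; then Me3OBF4, CH2Cl2, 0 °C
Reagents that add atoms: trimethyloxonium tetrafluoroborate, C[O+](C)C.F[B-](F)(F)F
Why: Reductive-acylation route to Fischer carbene complexes, in which the nucleophilic pentacarbonylchromate dianion is acylated by the neutrally generated acid chloride and the acylchromate oxygen is methylated by the oxonium salt; no electrophilic halogen or organolithium meets the electron-rich ring E, and the alkene geometry of 5 is carried through.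

Step 5
Reactants: 10 pentacarbonyl[(E)-1,3-dimethoxy-2-(2,4,6-trimethoxyphenyl)prop-2-en-1-ylidene]chromium; 11 ethoxyacetylene
Product: 16 6-ethoxy-2,4-dimethoxy-3-(2,4,6-trimethoxyphenyl)phenol, via tetracarbonyl vinylcarbene complex 12 (not isolated), via chromium-bound dienylketene 13 (not isolated), via chromium-bound cyclohexadienone 14 (not isolated), via tricarbonylchromium phenol complex 15 (not isolated)
Conditions: 11 (2 equiv, slow addition), THF, 45 °C, sealed vessel; then air, CH2Cl2, rt
Reagents that add atoms: none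
Why: Thermal loss of one CO from 10 lets the alkyne insert into the Cr=C bond to give 12, CO insertion gives ketene 13, ring closure gives dienone 14, enolisation of the C6 hydrogen gives phenol complex 15, and air strips the Cr(CO)3 fragment. This is a Dötz benzannulation of an alkenyl(alkoxy)carbene chromium complex with a terminal alkyne, here with the less common ynol ether as partner. Ring D closes by a thermally allowed disrotatory 6π-electrocyclisation of the dienylketene that forms C1–C6, and no stereocentre survives. The step needs regioselective insertion: the unsubstituted, nucleophilic alkyne carbon bonds to the electrophilic carbene carbon (C3–C4) and the ethoxy-bearing carbon stays on chromium to take up CO (C1–C2), as both the steric rule for terminal alkynes and the polarity of the ynol ether require. It also needs CO insertion to outrun five-membered ring closure, which chromium, an alkenyl carbene and a coordinating solvent favour. Ring E rides as a spectator on the α-carbon, so the crowded biaryl bond exists before ring D does.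

Step 6
Reactants: 17 2,6-difluoro-4-methoxybenzaldehyde; 18 4-bromo-2,6-dimethoxyphenol (2.2 equiv)
Product: 20 2,6-bis(4-bromo-2,6-dimethoxyphenoxy)-4-methoxybenzaldehyde, via monoaryl ether 19 (not isolated)
Conditions: Cs2CO3, DMAc, 110 °C
Reagents that add atoms: none
Why: Two successive SNAr displacements of fluoride ortho to the formyl group through Meisenheimer adducts, while the unactivated aryl bromides of 18 stay intact.

Step 7
Reactants: 20 2,6-bis(4-bromo-2,6-dimethoxyphenoxy)-4-methoxybenzaldehyde
Product: 22 2,6-bis(4-bromo-2,6-dimethoxyphenoxy)-4-methoxyphenol, via aryl formate 21 (not isolated)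
Conditions: mCPBA, CH2Cl2, 0 °C → rt; then K2CO3 (cat.), MeOH, rt
Reagents that add atoms: mCPBA, OOC(=O)c1cccc(Cl)c1
Why: Baeyer–Villiger oxidation of the aldehyde with a Dakin-type outcome, in which the electron-rich trioxygenated aryl group migrates in preference to hydrogen and mild methanolysis of the formate frees the ring B C2 hydroxyl.

Step 8
Reactants: 22 2,6-bis(4-bromo-2,6-dimethoxyphenoxy)-4-methoxyphenol; 23 (3,5-dimethoxyphenyl)boronic acid
Product: 24 1,3-bis(4-bromo-2,6-dimethoxyphenoxy)-2-(3,5-dimethoxyphenoxy)-5-methoxybenzene (ring A–B–C dibromide)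
Conditions: Cu(OAc)2 (2 equiv), pyridine, 4 Å MS, CH2Cl2, air, rt
Reagents that add atoms: none
Why: Chan–Lam oxidative O-arylation at room temperature, which tolerates phenols flanked by two ortho substituents and leaves aryl bromides untouched.

Step 9
Reactants: 24 ring A–B–C dibromide; 16 6-ethoxy-2,4-dimethoxy-3-(2,4,6-trimethoxyphenyl)phenol (2.4 equiv)
Product: 26 1,3-bis{4-[6-ethoxy-2,4-dimethoxy-3-(2,4,6-trimethoxyphenyl)phenoxy]-2,6-dimethoxyphenoxy}-2-(3,5-dimethoxyphenoxy)-5-methoxybenzene, via monocoupled bromide 25 (not isolated)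
Conditions: CuI (20 mol %), picolinic acid (40 mol %), K3PO4, DMSO, 100 °C, argon
Reagents that add atoms: none
Why: Ligand-accelerated Ullmann diaryl ether synthesis; each bromide of 24 sits between two ring hydrogens, so only the phenol partner is hindered, a case the picolinate–copper system is suited to.

Step 10
Reactants: 26 fully O-alkylated precursor
Product: 27 CNP0227063.0, 3,5-bis{4-[2,4,6-trihydroxy-3-(2,4,6-trihydroxyphenyl)phenoxy]-2,6-dihydroxyphenoxy}-4-(3,5-dihydroxyphenoxy)phenol
Conditions: BBr3 (60 equiv), CH2Cl2, −78 °C → rt; then MeOH, H2O, 0 °C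
Reagents that add atoms: none
Why: Lewis acid-mediated dealkylation of the seventeen methyl and two ethyl aryl ethers by bromide attack at the O-alkyl carbon; the diaryl ether and biaryl bonds offer no sp3 carbon and should persist, and the product has no ortho- or para-dihydroxy pair open to quinone formation.

Compound list
1 | 2-(2,4,6-trimethoxyphenyl)acetic acid | COc1cc(OC)c(CC(=O)O)c(OC)c1 | starting material
2 | methyl 2-(2,4,6-trimethoxyphenyl)acetate | COC(=O)Cc1c(OC)cc(OC)cc1OC | intermediate
3 | sodium enolate of methyl 3-oxo-2-(2,4,6-trimethoxyphenyl)propanoate (delocalised, geometry not fixed) | [Na+].[O-]C=C(C(=O)OC)c1c(OC)cc(OC)cc1OC | intermediate (not isolated)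
4 | methyl (E)-3-methoxy-2-(2,4,6-trimethoxyphenyl)prop-2-enoate | CO/C=C(/C(=O)OC)c1c(OC)cc(OC)cc1OC | intermediate
5 | (E)-3-methoxy-2-(2,4,6-trimethoxyphenyl)prop-2-enoic acid | CO/C=C(/C(=O)O)c1c(OC)cc(OC)cc1OC | intermediate
6 | chromium hexacarbonyl, Cr(CO)6 | [Cr](=C=O)(=C=O)(=C=O)(=C=O)(=C=O)=C=O | starting material
7 | (E)-3-methoxy-2-(2,4,6-trimethoxyphenyl)prop-2-enoyl chloride | CO/C=C(/C(Cl)=O)c1c(OC)cc(OC)cc1OC | intermediate (not isolated)
8 | disodium pentacarbonylchromate, Na2Cr(CO)5 | [Na+].[Na+].[Cr-2](=C=O)(=C=O)(=C=O)(=C=O)=C=O | intermediate (not isolated)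
9 | sodium pentacarbonyl[(E)-3-methoxy-1-oxido-2-(2,4,6-trimethoxyphenyl)prop-2-en-1-ylidene]chromate | [Na+].[O-]C(=[Cr](=C=O)(=C=O)(=C=O)(=C=O)=C=O)/C(=C/OC)c1c(OC)cc(OC)cc1OC | intermediate (not isolated)
10 | pentacarbonyl[(E)-1,3-dimethoxy-2-(2,4,6-trimethoxyphenyl)prop-2-en-1-ylidene]chromium | COC(=[Cr](=C=O)(=C=O)(=C=O)(=C=O)=C=O)/C(=C/OC)c1c(OC)cc(OC)cc1OC | intermediate (key-step precursor)
11 | ethoxyacetylene | CCOC#C | starting material
12 | tetracarbonyl[(2E,4E)-1-ethoxy-3,5-dimethoxy-4-(2,4,6-trimethoxyphenyl)penta-2,4-dien-1-ylidene]chromium | CCOC(=[Cr](=C=O)(=C=O)(=C=O)=C=O)/C=C(OC)\C(=C\OC)c1c(OC)cc(OC)cc1OC | intermediate (not isolated)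
13 | (3E,5E)-2-ethoxy-4,6-dimethoxy-5-(2,4,6-trimethoxyphenyl)hexa-1,3,5-trien-1-one, bound to a Cr(CO)3 fragment | CCOC(=C=O)/C=C(OC)\C(=C\OC)c1c(OC)cc(OC)cc1OC.[Cr](=C=O)(=C=O)=C=O | intermediate (not isolated)
14 | 2-ethoxy-4,6-dimethoxy-5-(2,4,6-trimethoxyphenyl)cyclohexa-2,4-dien-1-one (racemic at C6, transient), bound to a Cr(CO)3 fragment | CCOC1=CC(OC)=C(c2c(OC)cc(OC)cc2OC)C(OC)C1=O.[Cr](=C=O)(=C=O)=C=O | intermediate (not isolated)
15 | tricarbonylchromium complex of phenol 16 | Oc1c(OCC)cc(OC)c(-c2c(OC)cc(OC)cc2OC)c1OC.[Cr](=C=O)(=C=O)=C=O | intermediate (not isolated)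
16 | 6-ethoxy-2,4-dimethoxy-3-(2,4,6-trimethoxyphenyl)phenol | Oc1c(OCC)cc(OC)c(-c2c(OC)cc(OC)cc2OC)c1OC | intermediate (key-step product)
17 | 2,6-difluoro-4-methoxybenzaldehyde | COc1cc(F)c(C=O)c(F)c1 | starting material
18 | 4-bromo-2,6-dimethoxyphenol | COc1cc(Br)cc(OC)c1O | starting material
19 | 2-(4-bromo-2,6-dimethoxyphenoxy)-6-fluoro-4-methoxybenzaldehyde | COc1cc(F)c(C=O)c(Oc2c(OC)cc(Br)cc2OC)c1 | intermediate (not isolated)
20 | 2,6-bis(4-bromo-2,6-dimethoxyphenoxy)-4-methoxybenzaldehyde | COc1cc(Oc2c(OC)cc(Br)cc2OC)c(C=O)c(Oc2c(OC)cc(Br)cc2OC)c1 | intermediate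
21 | 2,6-bis(4-bromo-2,6-dimethoxyphenoxy)-4-methoxyphenyl formate | COc1cc(Oc2c(OC)cc(Br)cc2OC)c(OC=O)c(Oc2c(OC)cc(Br)cc2OC)c1 | intermediate (not isolated)
22 | 2,6-bis(4-bromo-2,6-dimethoxyphenoxy)-4-methoxyphenol | COc1cc(Oc2c(OC)cc(Br)cc2OC)c(O)c(Oc2c(OC)cc(Br)cc2OC)c1 | intermediate
23 | (3,5-dimethoxyphenyl)boronic acid | COc1cc(OC)cc(B(O)O)c1 | starting material
24 | 1,3-bis(4-bromo-2,6-dimethoxyphenoxy)-2-(3,5-dimethoxyphenoxy)-5-methoxybenzene | COc1cc(OC)cc(Oc2c(Oc3c(OC)cc(Br)cc3OC)cc(OC)cc2Oc2c(OC)cc(Br)cc2OC)c1 | intermediate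
25 | 24 with one bromine replaced by the aryloxy group of 16 | COc1cc(OC)cc(Oc2c(Oc3c(OC)cc(Br)cc3OC)cc(OC)cc2Oc2c(OC)cc(Oc3c(OCC)cc(OC)c(-c4c(OC)cc(OC)cc4OC)c3OC)cc2OC)c1 | intermediate (not isolated)
26 | 1,3-bis{4-[6-ethoxy-2,4-dimethoxy-3-(2,4,6-trimethoxyphenyl)phenoxy]-2,6-dimethoxyphenoxy}-2-(3,5-dimethoxyphenoxy)-5-methoxybenzene | COc1cc(OC)cc(Oc2c(Oc3c(OC)cc(Oc4c(OCC)cc(OC)c(-c5c(OC)cc(OC)cc5OC)c4OC)cc3OC)cc(OC)cc2Oc2c(OC)cc(Oc3c(OCC)cc(OC)c(-c4c(OC)cc(OC)cc4OC)c3OC)cc2OC)c1 | intermediate
27 | CNP0227063.0, 3,5-bis{4-[2,4,6-trihydroxy-3-(2,4,6-trihydroxyphenyl)phenoxy]-2,6-dihydroxyphenoxy}-4-(3,5-dihydroxyphenoxy)phenol (no stereocentre) | Oc1cc(O)cc(Oc2c(Oc3c(O)cc(Oc4c(O)cc(O)c(-c5c(O)cc(O)cc5O)c4O)cc3O)cc(O)cc2Oc2c(O)cc(Oc3c(O)cc(O)c(-c4c(O)cc(O)cc4O)c3O)cc2O)c1 | target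

Total step count: 10. Longest linear sequence: 7 (steps 1–5, 9 and 10); the ring A–B–C branch (steps 6–8) joins at step 9.

Steps most likely to fail

Step 5 (benzannulation). After the ynol ether has inserted, the new carbene carbon carries an ethoxy donor, so CO insertion may be slow. The intermediate could then divert to five-membered ring closure, or the alkyne could oligomerise on chromium; the push–pull β-methoxyvinyl complex may also be slow to lose CO. The fallback sets out from 10 and separates insertion from CO uptake. Compounds 10 and 11 would be combined in CH2Cl2 under CO (1 atm) at 0 °C → rt, where an electron-rich alkyne can add to the carbene carbon without prior CO loss. This should give the donor-stabilised dienylcarbene complex pentacarbonyl[(2E,4E)-1-ethoxy-3,5-dimethoxy-4-(2,4,6-trimethoxyphenyl)penta-2,4-dien-1-ylidene]chromium F1. Irradiation of F1 (Pyrex-filtered medium-pressure Hg lamp, THF, CO 1 atm, rt) would then drive CO insertion photochemically to the chromium ketene, which closes by the same 6π pathway. This is the known photochemical benzannulation of dienylcarbene complexes to ortho-alkoxyphenols, and light also equilibrates the central alkene geometry. It comes back to the route at 16.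

Step 9 (double Ullmann etherification). Copper insertion into the electron-rich bromides may be slow, so that hydrodebromination, stalling at the monoether, or oxidative degradation of the hindered phenolate at 100 °C competes. The fallback sets out from 24 and inverts the polarity of the coupling. Double bromine–lithium exchange with in-situ borate trapping (n-BuLi, B(OiPr)3, THF, −78 °C; aq. NH4Cl) would give {[2-(3,5-dimethoxyphenoxy)-5-methoxy-1,3-phenylene]bis(oxy-3,5-dimethoxy-4,1-phenylene)}diboronic acid F2. Chan–Lam coupling of F2 with 16 (Cu(OAc)2, pyridine, 4 Å MS, CH2Cl2, air, rt) then forms both ethers at room temperature from an unhindered boronic acid. It comes back to the route at 26.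

Step 10 (nineteen-fold dealkylation). Partially cleaved boron phenoxides may precipitate and stop the cleavage short, and the free polyphenol may be lost by air oxidation or irreversible adsorption during aqueous work-up and chromatography. The fallback sets out from 26 and changes the isolation to capture, purification and release. The crude BBr3 product would be peracetylated (Ac2O, pyridine, DMAP, rt) to the nonadecaacetate of 27 F3. F3 is chromatographed on silica, where under-cleaved congeners separate and can be returned to BBr3. Acid methanolysis (HCl in MeOH, rt, argon) followed by evaporation then releases the phenol without a basic or aqueous stage. It comes back to the route at 27.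

Further compounds
F1 | step 5 | pentacarbonyl[(2E,4E)-1-ethoxy-3,5-dimethoxy-4-(2,4,6-trimethoxyphenyl)penta-2,4-dien-1-ylidene]chromium | CCOC(=[Cr](=C=O)(=C=O)(=C=O)(=C=O)=C=O)/C=C(OC)\C(=C\OC)c1c(OC)cc(OC)cc1OC
F2 | step 9 | {[2-(3,5-dimethoxyphenoxy)-5-methoxy-1,3-phenylene]bis(oxy-3,5-dimethoxy-4,1-phenylene)}diboronic acid | COc1cc(OC)cc(Oc2c(Oc3c(OC)cc(B(O)O)cc3OC)cc(OC)cc2Oc2c(OC)cc(B(O)O)cc2OC)c1
F3 | step 10 | nonadecaacetate of 27 (every hydroxyl acetylated) | CC(=O)Oc1cc(OC(C)=O)cc(Oc2c(Oc3c(OC(C)=O)cc(Oc4c(OC(C)=O)cc(OC(C)=O)c(-c5c(OC(C)=O)cc(OC(C)=O)cc5OC(C)=O)c4OC(C)=O)cc3OC(C)=O)cc(OC(C)=O)cc2Oc2c(OC(C)=O)cc(Oc3c(OC(C)=O)cc(OC(C)=O)c(-c4c(OC(C)=O)cc(OC(C)=O)cc4OC(C)=O)c3OC(C)=O)cc2OC(C)=O)c1
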